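**Plan**
1. Retrosynthesis: the O2 and O7 benzoates are cut first, then the C1–O bond of the ring-fused oxirane. With the ring numbered C1 (oxirane carbon carrying C7), C2, C3, C4=C5, C6 (oxirane CH), the unit O7–C7–C1(–O–C6) is a 2,3-epoxy alcohol, so the C1/C6 oxirane is the Payne isomer of a C1–C7 spiro-oxirane with a free 6-OH.
2. The spiro-oxirane is cut to a C1=C7 methylene (C1–C7 from a C1 ketone), and the C6–O bond to an allylic epoxide of enantiopure bromobenzene cis-dihydrodiol, which supplies the carbocycle, C2 and C3.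
3. Forward order of rings: carbocycle bought; a transient C1/C6 oxirane (opened at C6); the C1/C7 spiro-oxirane; the Payne step turns it into the final C1/C6 oxirane.
4. Stereochemistry: C2 and C3 come from the enzymatic diol; C6 from anti epoxidation then anti opening (O6 cis to O2/O3); C1 from peracid attack anti to O2/O6, then inverted by the intramolecular SN2 of the Payne step.
5. Protecting groups: an allylic oxirane does not survive acid, so O2/O3 are PMB ethers (removed with DDQ) and O6/O3 carry silyl groups (removed with fluoride); O2 is benzoylated while O3 is silylated.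

Key step: step 10

Assumption: diol 1 (the whole-cell cis-dihydroxylation product of bromobenzene) is bought as the single (1S,2S) enantiomer, and its configuration fixes that of the whole route.
Locants and faces: ring carbons keep the target numbering throughout (C2, C3 = diol carbons of 1, C3 next to the C–Br carbon C4). α is the face carrying O2 and O3; β is the opposite face.

Step 1
Reactants: 1 (1S,2S)-3-bromocyclohexa-3,5-diene-1,2-diol
Product: 2 (5S,6S)-1-bromo-5,6-bis[(4-methoxybenzyl)oxy]cyclohexa-1,3-diene (bis-PMB ether of 1)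
Conditions: NaH, PMBCl, Bu4NI (cat.), DMF, 0 °C to rt
Reagents that add atoms: 4-methoxybenzyl chloride, COc1ccc(CCl)cc1
Why: Double Williamson etherification; PMB ethers survive base, peracid, titanium and tin reagents, cannot migrate or attack in step 10, and come off oxidatively without acid, while C2 and C3 are untouched.

Step 2
Reactants: 2 bis-PMB diene
Product: 3 4-bromo-2α,3α-bis(PMB-oxy)-7-oxabicyclo[4.1.0]hept-4-ene with the C1/C6 oxirane on the β-face
Conditions: mCPBA, NaHCO3, CH2Cl2, 0 °C
Reagents that add atoms: 3-chloroperoxybenzoic acid, O=C(OO)c1cccc(Cl)c1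
Why: Prilezhaev epoxidation should take the electron-richer, unhalogenated C1=C6 bond from the face anti to the neighbouring C2 ether, as is usual for O-protected arene cis-dihydrodiols.

Step 3
Reactants: 3 β-epoxide
Product: 4 4-bromo-2α,3α-bis(PMB-oxy)cyclohex-4-ene-1β,6α-diol (trans-diol)
Conditions: 10% aq KOH, DMSO, 70 °C
Reagents that add atoms: water, O
Why: Hydroxide should open the vinyl oxirane by SN2 attack at the allylic carbon C6 from the α-face (inversion), which sets O6 cis to O2/O3 and leaves the C1 hydroxyl on the β-face.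

Step 4
Reactants: 4 trans-diol
Product: 5 6α-O-TBS ether of 4 (1β-OH free)
Conditions: TBSCl (1.1 equiv), imidazole, DMF, 0 °C
Reagents that add atoms: tert-butyldimethylsilyl chloride, CC(C)(C)[Si](C)(C)Cl
Why: Monosilylation with a bulky silyl chloride should pick the allylic C6 hydroxyl, which has one substituted sp3 neighbour, over the C1 hydroxyl flanked by two oxygenated carbons.

Step 5
Reactants: 5 mono-TBS ether
Product: 6 4-bromo-6α-(TBS-oxy)-2α,3α-bis(PMB-oxy)cyclohex-4-en-1-one
Conditions: Dess–Martin periodinane, NaHCO3, CH2Cl2, 0 °C to rt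
Reagents that add atoms: none
Why: Dess–Martin oxidation is buffered and non-basic, so the α,α′-dioxygenated ketone should form without epimerising C2 or C6 or moving the β,γ-double bond into conjugation.

Step 6
Reactants: 6 ketone
Product: 7 4-bromo-1-methylidene-6α-(TBS-oxy)-2α,3α-bis(PMB-oxy)cyclohex-4-ene
Conditions: Tebbe reagent, pyridine, THF/toluene, −40 to 0 °C
Reagents that add atoms: Tebbe reagent, C[Al-]1(C)C[Ti]([Cl+]1)(C1C=CC=C1)C1C=CC=C1
Why: Tebbe methylenation (titanium methylidene, [2+2] then cycloreversion) is non-basic and so suits this hindered, enolisable α-alkoxy ketone; it brings in C7.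

Step 7
Reactants: 7 methylidene compound
Product: 8 bromo spiro-epoxide: C1/C7 spiro-oxirane with oxygen β and C7 α, 4-bromo, 6α-OTBS, 2α,3α-bis(PMB-oxy)
Conditions: mCPBA (excess), NaHCO3, CH2Cl2, rt
Reagents that add atoms: 3-chloroperoxybenzoic acid, O=C(OO)c1cccc(Cl)c1
Why: Prilezhaev epoxidation of the 1,1-disubstituted exocyclic alkene (the bromoalkene is inert) should occur on the β-face, away from the two flanking α-oriented allylic oxygens O2 and O6, which sets C1 with the spiro oxygen trans to O6.

Step 8
Reactants: 8 bromo spiro-epoxide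
Product: 9 debrominated spiro-epoxide (C4=C5), 6α-OTBS, 2α,3α-bis(PMB-oxy)
Conditions: Bu3SnH (0.5 M), AIBN (cat.), toluene, 80 °C
Reagents that add atoms: none
Why: Radical-chain hydrodebromination of the vinyl bromide with tin hydride is routine on halodiol-derived cyclitols, and the ethers, the silyl ether and the non-allylic oxirane are inert to it.

Step 9
Reactants: 9 spiro-epoxy silyl ether
Product: 10 spiro-epoxy alcohol: C1/C7 spiro-oxirane (O β, C7 α), free 6α-OH, 2α,3α-bis(PMB-oxy), C4=C5
Conditions: HF·pyridine, pyridine, THF, 0 °C to rt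
Reagents that add atoms: none
Why: Pyridine-buffered HF desilylation generates no alkoxide, so the epoxy alcohol should be isolated unrearranged; the PMB ethers and the oxygen-flanked spiro-oxirane tolerate the reagent.

Step 10
Reactants: 10 spiro-epoxy alcohol; 11 benzoyl chloride
Product: 13 [(1S,2R,3R,6S)-2,3-bis(PMB-oxy)-7-oxabicyclo[4.1.0]hept-4-en-1-yl]methyl benzoate, via ring-fused epoxy alkoxide 12 (not isolated)
Conditions: NaH, THF, 0 °C to rt; then BzCl, 0 °C
Reagents that add atoms: benzoyl chloride (11), O=C(Cl)c1ccccc1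
Why: NaH gives the C6 alkoxide, which lies anti-periplanar to the spiro C1–O7 bond and displaces it at C1 in an intramolecular SN2 reaction, so the C1–O6 bond of the ring-fused oxirane forms while O7 leaves as the primary C7 alkoxide, which benzoyl chloride then acylates. The closest known reaction type is the Payne rearrangement of 2,3-epoxy alcohols under aprotic conditions with capture of the released alkoxide in the same flask. The new oxirane (C1, C6, O6) closes in a 3-exo-tet mode as the spiro-oxirane opens. C1 is the one stereocentre newly set: it is inverted, so C7 ends trans to the oxirane, an outcome dictated by the α-configuration of O6 at C6, which is retained and places the oxirane cis to O2 and O3. The step needs a single nucleophilic oxygen and a favourable equilibrium: O2 and O3 are PMB ethers that can neither attack nor migrate, and the equilibrium should favour the trisubstituted, alkene-conjugated oxirane with the primary alkoxide, which is drained further by the faster acylation of that unhindered alkoxide.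

Step 11
Reactants: 13 bis-PMB epoxy benzoate
Product: 14 [(1R,2R,3R,6S)-2,3-dihydroxy-7-oxabicyclo[4.1.0]hept-4-en-1-yl]methyl benzoate
Conditions: DDQ (2.6 equiv), CH2Cl2/pH 7 phosphate buffer, 0 °C to rt
Reagents that add atoms: none
Why: Oxidative PMB cleavage with DDQ in buffered wet dichloromethane should free the cis-diol under neutral conditions, which is the reason no acid-labile acetal is carried past the point where the acid-sensitive allylic oxirane exists.

Step 12
Reactants: 14 diol; 11 benzoyl chloride
Product: 16 [(1S,2R,3R,6S)-2-(benzoyloxy)-3-(triethylsilyloxy)-7-oxabicyclo[4.1.0]hept-4-en-1-yl]methyl benzoate, via 3-O-triethylsilyl ether 15 (not isolated)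
Conditions: TESCl (1.1 equiv), imidazole, CH2Cl2, −20 °C; then Et3N, DMAP, BzCl, 0 °C to rt
Reagents that add atoms: chlorotriethylsilane, CC[Si](Cl)(CC)CC; benzoyl chloride (11), O=C(Cl)c1ccccc1
Why: Silylation should prefer the unhindered allylic C3 hydroxyl over the C2 hydroxyl next to the fully substituted C1, after which DMAP-catalysed benzoylation acylates the remaining C2 hydroxyl in the same flask.

Step 13
Reactants: 16 silyl ether dibenzoate
Product: 17 [(1S,2R,3R,6S)-2-(benzoyloxy)-3-hydroxy-7-oxabicyclo[4.1.0]hept-4-en-1-yl]methyl benzoate (target)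
Conditions: TBAF/AcOH (1:1), THF, 0 °C
Reagents that add atoms: none
Why: Acetic-acid-buffered fluoride desilylation is neutral, so neither benzoate migration from O2 to O3 nor opening of the allylic oxirane should occur.

**Compound list**
1 | (1S,2S)-3-bromocyclohexa-3,5-diene-1,2-diol | O[C@H]1C=CC=C(Br)[C@H]1O | starting material
2 | (5S,6S)-1-bromo-5,6-bis[(4-methoxybenzyl)oxy]cyclohexa-1,3-diene | COc1ccc(CO[C@H]2C=CC=C(Br)[C@H]2OCc2ccc(OC)cc2)cc1 | intermediate
3 | 4-bromo-2α,3α-bis(PMB-oxy)-7-oxabicyclo[4.1.0]hept-4-ene, β-oxirane | COc1ccc(CO[C@H]2[C@@H]3O[C@@H]3C=C(Br)[C@H]2OCc2ccc(OC)cc2)cc1 | intermediate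
4 | 4-bromo-2α,3α-bis(PMB-oxy)cyclohex-4-ene-1β,6α-diol | COc1ccc(CO[C@H]2[C@H](O)[C@@H](O)C=C(Br)[C@H]2OCc2ccc(OC)cc2)cc1 | intermediate
5 | 6α-O-TBS ether of 4 | COc1ccc(CO[C@H]2[C@H](O)[C@@H](O[Si](C)(C)C(C)(C)C)C=C(Br)[C@H]2OCc2ccc(OC)cc2)cc1 | intermediate
6 | 4-bromo-6α-(TBS-oxy)-2α,3α-bis(PMB-oxy)cyclohex-4-en-1-one | COc1ccc(CO[C@H]2C(=O)[C@@H](O[Si](C)(C)C(C)(C)C)C=C(Br)[C@H]2OCc2ccc(OC)cc2)cc1 | intermediate
7 | 4-bromo-1-methylidene-6α-(TBS-oxy)-2α,3α-bis(PMB-oxy)cyclohex-4-ene | COc1ccc(CO[C@H]2C(=C)[C@@H](O[Si](C)(C)C(C)(C)C)C=C(Br)[C@H]2OCc2ccc(OC)cc2)cc1 | intermediate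
8 | bromo spiro-epoxide (C1/C7 oxirane, O β, C7 α; 6α-OTBS; 2α,3α-OPMB) | COc1ccc(CO[C@H]2[C@@]3(CO3)[C@@H](O[Si](C)(C)C(C)(C)C)C=C(Br)[C@H]2OCc2ccc(OC)cc2)cc1 | intermediate
9 | debrominated spiro-epoxy silyl ether | COc1ccc(CO[C@H]2[C@@]3(CO3)[C@@H](O[Si](C)(C)C(C)(C)C)C=C[C@H]2OCc2ccc(OC)cc2)cc1 | intermediate
10 | spiro-epoxy alcohol (C1/C7 oxirane, O β; 6α-OH; 2α,3α-OPMB) | COc1ccc(CO[C@H]2[C@@]3(CO3)[C@@H](O)C=C[C@H]2OCc2ccc(OC)cc2)cc1 | intermediate
11 | benzoyl chloride | O=C(Cl)c1ccccc1 | starting material
12 | [(1S,2R,3R,6S)-2,3-bis(PMB-oxy)-7-oxabicyclo[4.1.0]hept-4-en-1-yl]methanol (present as its sodium alkoxide) | COc1ccc(CO[C@H]2[C@@]3(CO)O[C@H]3C=C[C@H]2OCc2ccc(OC)cc2)cc1 | intermediate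
13 | [(1S,2R,3R,6S)-2,3-bis(PMB-oxy)-7-oxabicyclo[4.1.0]hept-4-en-1-yl]methyl benzoate | COc1ccc(CO[C@H]2[C@@]3(COC(=O)c4ccccc4)O[C@H]3C=C[C@H]2OCc2ccc(OC)cc2)cc1 | intermediate
14 | [(1R,2R,3R,6S)-2,3-dihydroxy-7-oxabicyclo[4.1.0]hept-4-en-1-yl]methyl benzoate | O=C(OC[C@]12O[C@H]1C=C[C@@H](O)[C@H]2O)c1ccccc1 | intermediate
15 | 3-O-triethylsilyl ether of 14 | O=C(OC[C@]12O[C@H]1C=C[C@@H](O[Si](CC)(CC)CC)[C@H]2O)c1ccccc1 | intermediate
16 | [(1S,2R,3R,6S)-2-(benzoyloxy)-3-(triethylsilyloxy)-7-oxabicyclo[4.1.0]hept-4-en-1-yl]methyl benzoate | O=C(OC[C@]12O[C@H]1C=C[C@@H](O[Si](CC)(CC)CC)[C@H]2OC(=O)c1ccccc1)c1ccccc1 | intermediate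
17 | [(1S,2R,3R,6S)-2-(benzoyloxy)-3-hydroxy-7-oxabicyclo[4.1.0]hept-4-en-1-yl]methyl benzoate | O=C(OC[C@]12O[C@H]1C=C[C@@H](O)[C@H]2OC(=O)c1ccccc1)c1ccccc1 | target

Total step count: 13. Longest linear sequence: 13 steps (1 to 17).

**Steps most likely to fail**

1. Step 10 (key step). What may go wrong: acylation of the secondary alkoxide before it has rearranged, or an equilibrium that holds part of the material on the spiro side. Fallback, leaving at 10 and returning at 13: 10 is equilibrated under classical protic Payne conditions (0.5 M NaOH, t-BuOH/H2O, rt); the free ring-fused epoxy alcohol 12 is isolated by chromatography, with unrearranged 10 recycled; 12 is then benzoylated separately (BzCl, pyridine, 0 °C) to give 13. No new compound arises.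

2. Step 11. What may go wrong: capture of the benzylic oxocarbenium ion by the neighbouring hydroxyl (arylidene acetal formation and over-oxidation), and acid-promoted opening of the allylic oxirane during the double oxidative debenzylation. Fallback, leaving at 9 and returning at 14: the PMB ethers are removed with DDQ already at 9, where no allylic oxirane is present, giving the spiro-epoxy silyl ether diol F1. Trimethyl orthoformate with catalytic PPTS masks the cis-diol as the base-stable cyclic orthoformate F2 (either epimer at the orthoester carbon). TBAF frees O6 to give the spiro-epoxy alcohol F3. NaH and then benzoyl chloride effect the same rearrangement and capture, giving the ring-fused epoxy benzoate F4. A short exposure to pH 4–5 acetate buffer in THF, under which an orthoester should hydrolyse far faster than the oxirane opens, gives the hydroxy formate F5 (position of the formyl group immaterial), and KHCO3 in methanol removes the formyl group to give 14.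

3. Step 12. What may go wrong: insufficient discrimination between the two secondary hydroxyls in the silylation, and sluggish acylation of the hindered C2 hydroxyl. Fallback, leaving at 14 and returning at 17: the allylic C3 hydroxyl alone is oxidised with activated MnO2 to the epoxy enone F6; the remaining C2 hydroxyl is benzoylated (BzCl, pyridine) to give the keto dibenzoate F7; Luche reduction (NaBH4, CeCl3, MeOH, −78 °C), with hydride delivery anti to the adjacent α-benzoyloxy group, should give the 3α-alcohol 17 directly.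

Further compounds
F0 | step 10 | none | none
F1 | step 11 | spiro-epoxy silyl ether diol (9 without PMB groups) | O[C@H]1[C@@]2(CO2)[C@@H](O[Si](C)(C)C(C)(C)C)C=C[C@H]1O
F2 | step 11 | cyclic orthoformate (2-methoxy-1,3-dioxolane) of F1 | COC1O[C@H]2[C@@]3(CO3)[C@@H](O[Si](C)(C)C(C)(C)C)C=C[C@H]2O1
F3 | step 11 | spiro-epoxy alcohol with O2,O3-orthoformate | COC1O[C@H]2[C@@]3(CO3)[C@@H](O)C=C[C@H]2O1
F4 | step 11 | ring-fused epoxy C7 benzoate with O2,O3-orthoformate | COC1O[C@H]2[C@@]3(COC(=O)c4ccccc4)O[C@H]3C=C[C@H]2O1
F5 | step 11 | hydroxy formate (3-O-formyl derivative of 14 drawn) | O=C(OC[C@]12O[C@H]1C=C[C@@H](OC=O)[C@H]2O)c1ccccc1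
F6 | step 12 | epoxy enone (3-oxo derivative of 14) | O=C(OC[C@]12O[C@H]1C=CC(=O)[C@H]2O)c1ccccc1
F7 | step 12 | keto dibenzoate (2-O-benzoyl derivative of F6) | O=C(OC[C@]12O[C@H]1C=CC(=O)[C@H]2OC(=O)c1ccccc1)c1ccccc1
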